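The synthesis rests on closing ring C at the aryl ether bond O1–C8a. C8a of ring A is ortho to the C4 carbonyl and meta to the oxygens on C5 and C7, so a fluorine placed there serves first as a metalation director while ring A is assembled and then as an SNAr leaving group. Three directed metalations of 5-fluororesorcinol bis-MOM ether install the hydroxyethyl, prenyl and acyl groups; the acyl partner is a Weinreb amide whose (S)-carbinol is set by asymmetric transfer hydrogenation. In the key step catalytic fluoride frees the silylated C2 alkoxide, which displaces the C8a fluorine, closes ring C and fixes the 8-prenyl/6-hydroxyethyl pattern.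

Key step: step 9

Assumption: n-BuLi in diethyl ether metalates 2 between its two MOM ethers (double chelation) and not next to fluorine. 5-Fluororesorcinol, methyl vanillate and N-methoxy-N-methylacetamide are taken as commercial.

Step 1
Reactants: 1 5-fluororesorcinol
Product: 2 1-fluoro-3,5-bis(methoxymethoxy)benzene
Conditions: MOMCl, i-Pr2NEt, CH2Cl2, 0 °C to rt
Reagents that add atoms: chloromethyl methyl ether (MOMCl), COCCl
Why: Williamson-type O-alkylation of both phenols should give the bis-MOM ether, whose acetal oxygens direct the later metalations and are removed by acid at the end.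

Step 2
Reactants: 2 1-fluoro-3,5-bis(methoxymethoxy)benzene
Product: 5 tert-butyl{2-[4-fluoro-2,6-bis(methoxymethoxy)phenyl]ethoxy}dimethylsilane, via aryllithium 3 (not isolated), via lithium alkoxide 4 (not isolated)
Conditions: n-BuLi, Et2O, 0 °C; ethylene oxide, −78 °C to rt; then TBSCl, DMF, rt (one pot)
Reagents that add atoms: ethylene oxide, C1CO1; tert-butyldimethylsilyl chloride (TBSCl), CC(C)(C)[Si](C)(C)Cl
Why: Directed ortho-metalation at the carbon chelated by both MOM ethers (para to fluorine, so no LiF loss), epoxide opening by the aryllithium and O-silylation of the lithium alkoxide should place the protected hydroxyethyl group on the future C6.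

Step 3
Reactants: 5 tert-butyl{2-[4-fluoro-2,6-bis(methoxymethoxy)phenyl]ethoxy}dimethylsilane
Product: 8 tert-butyl{2-[4-fluoro-2,6-bis(methoxymethoxy)-3-(3-methylbut-2-en-1-yl)phenyl]ethoxy}dimethylsilane, via aryllithium 6 (not isolated), via arylcopper 7 (not isolated)
Conditions: n-BuLi, THF, −78 °C; CuBr·SMe2, −78 to −40 °C; prenyl bromide, −40 to 0 °C
Reagents that add atoms: prenyl bromide (1-bromo-3-methylbut-2-ene), CC(C)=CCBr
Why: The two remaining ring hydrogens are equivalent and each lies between fluorine and a MOM ether, so directed ortho-metalation is unambiguous, and copper-mediated SN2 allylation at the primary carbon of prenyl bromide should give the C-prenyl arene while the low temperature prevents LiF loss.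

Step 4
Reactants: 9 methyl vanillate
Product: 10 methyl 3-methoxy-4-(methoxymethoxy)benzoate
Conditions: MOMCl, i-Pr2NEt, CH2Cl2, 0 °C to rt
Reagents that add atoms: chloromethyl methyl ether (MOMCl), COCCl
Why: O-alkylation of the phenol should mask the only acidic proton of ring B with the same acid-labile group used on ring A.

Step 5
Reactants: 10 methyl 3-methoxy-4-(methoxymethoxy)benzoate
Product: 11 N-methoxy-3-[3-methoxy-4-(methoxymethoxy)phenyl]-N-methyl-3-oxopropanamide
Conditions: N-methoxy-N-methylacetamide, LiN(i-Pr)2 (LDA) (2.2 equiv each), THF, −78 °C; add 10, −78 to 0 °C; AcOH quench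
Reagents that add atoms: N-methoxy-N-methylacetamide, CC(=O)N(C)OC
Why: Crossed Claisen condensation of the amide enolate with the non-enolisable aryl ester should give the β-keto Weinreb amide, driven by deprotonation of the product by the second equivalent of enolate.

Step 6
Reactants: 11 N-methoxy-3-[3-methoxy-4-(methoxymethoxy)phenyl]-N-methyl-3-oxopropanamide
Product: 12 (3S)-3-hydroxy-N-methoxy-3-[3-methoxy-4-(methoxymethoxy)phenyl]-N-methylpropanamide
Conditions: RuCl[(S,S)-TsDPEN](p-cymene) (1 mol %), HCO2H/Et3N (5:2), DMF, 40 °C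
Reagents that add atoms: none
Why: Noyori–Ikariya asymmetric transfer hydrogenation of the aryl ketone, in which the (S,S)-catalyst should deliver hydride to the face that gives the (S)-carbinol as it does for acetophenones (aryl/η6-arene CH–π contact), sets the future C2 stereocenter.

Step 7
Reactants: 12 (3S)-3-hydroxy-N-methoxy-3-[3-methoxy-4-(methoxymethoxy)phenyl]-N-methylpropanamide
Product: 13 (3S)-N-methoxy-3-[3-methoxy-4-(methoxymethoxy)phenyl]-N-methyl-3-[(triethylsilyl)oxy]propanamide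
Conditions: TESCl, imidazole, CH2Cl2, 0 °C
Reagents that add atoms: chlorotriethylsilane (TESCl), CC[Si](Cl)(CC)CC
Why: O-silylation removes the acidic proton before the organolithium step and stores the C2 oxygen as a fluoride-labile latent alkoxide for the ring closure.

Step 8
Reactants: 8 tert-butyl{2-[4-fluoro-2,6-bis(methoxymethoxy)-3-(3-methylbut-2-en-1-yl)phenyl]ethoxy}dimethylsilane; 13 (3S)-N-methoxy-3-[3-methoxy-4-(methoxymethoxy)phenyl]-N-methyl-3-[(triethylsilyl)oxy]propanamide
Product: 16 (3S)-1-[3-(2-{[tert-butyl(dimethyl)silyl]oxy}ethyl)-6-fluoro-2,4-bis(methoxymethoxy)-5-(3-methylbut-2-en-1-yl)phenyl]-3-[3-methoxy-4-(methoxymethoxy)phenyl]-3-[(triethylsilyl)oxy]propan-1-one, via aryllithium 14 (not isolated), via tetrahedral adduct 15 (not isolated)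
Conditions: 8, n-BuLi, THF, −78 °C; then 13, −78 to −50 °C; AcOH, −78 °C
Reagents that add atoms: none
Why: Directed ortho-metalation of the last ring hydrogen (between fluorine and a MOM ether) followed by Weinreb ketone synthesis, whose chelated tetrahedral adduct prevents over-addition, should form the C4–C4a bond without touching the C2 stereocenter.

Step 9
Reactants: 16 (3S)-1-[3-(2-{[tert-butyl(dimethyl)silyl]oxy}ethyl)-6-fluoro-2,4-bis(methoxymethoxy)-5-(3-methylbut-2-en-1-yl)phenyl]-3-[3-methoxy-4-(methoxymethoxy)phenyl]-3-[(triethylsilyl)oxy]propan-1-one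
Product: 18 (2S)-6-(2-{[tert-butyl(dimethyl)silyl]oxy}ethyl)-2-[3-methoxy-4-(methoxymethoxy)phenyl]-5,7-bis(methoxymethoxy)-8-(3-methylbut-2-en-1-yl)-2,3-dihydro-4H-chromen-4-one, via alkoxide 17 (not isolated)
Conditions: Bu4N[Ph3SiF2] (TBAT, 10 mol %), DMF, 0 °C to rt
Reagents that add atoms: none
Why: Fluoride from TBAT attacks the triethylsilyl group of 16 and frees the C2 alkoxide 17, which adds to C8a (ipso to fluorine) to give a Meisenheimer anion delocalised through C4a into the C4 carbonyl; loss of fluoride restores ring A, and the expelled fluoride desilylates the next molecule, so the medium never holds a stoichiometric base. The closest known reaction types are the intramolecular SNAr etherification of ortho-fluoroaryl ketones (chromone and xanthone syntheses) and the fluoride-catalysed SNAr of silyl ethers with fluoroarenes. Ring C closes in a 6-exo-trig addition–elimination at the trigonal C8a. No new stereocenter is formed, and C2 keeps the (S) configuration from step 6 because its C–O bond is never broken. The step needs O1 attack at C8a to outrun retro-aldol cleavage and E1cB elimination across C2–C3, which the low steady-state alkoxide concentration, the lack of a proton shuttle and the ortho-carbonyl activation (both MOM-oxygens are meta to C8a) should secure. The 8-prenyl/6-hydroxyethyl regiochemistry is fixed because fluorine sits only on C8a while the oxygen on C5 stays masked as its MOM ether.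

Step 10
Reactants: 18 (2S)-6-(2-{[tert-butyl(dimethyl)silyl]oxy}ethyl)-2-[3-methoxy-4-(methoxymethoxy)phenyl]-5,7-bis(methoxymethoxy)-8-(3-methylbut-2-en-1-yl)-2,3-dihydro-4H-chromen-4-one
Product: 19 laxiflorin, (2S)-5,7-dihydroxy-2-(4-hydroxy-3-methoxyphenyl)-6-(2-hydroxyethyl)-8-(3-methylbut-2-en-1-yl)-2,3-dihydro-4H-chromen-4-one
Conditions: HCl (3 M aq.)/MeOH, 45 °C
Reagents that add atoms: none
Why: Acid-catalysed acetal exchange with methanol should cleave the three aryl MOM ethers and methanolysis should remove the primary TBS ether in one operation, under conditions mild enough to leave the prenyl alkene and the C2 stereocenter intact.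

Compound list
1 | 5-fluororesorcinol (5-fluorobenzene-1,3-diol) | Oc1cc(O)cc(F)c1 | starting material
2 | 1-fluoro-3,5-bis(methoxymethoxy)benzene | COCOc1cc(F)cc(OCOC)c1 | intermediate
3 | [4-fluoro-2,6-bis(methoxymethoxy)phenyl]lithium | [Li]c1c(OCOC)cc(F)cc1OCOC | intermediate
4 | lithium 2-[4-fluoro-2,6-bis(methoxymethoxy)phenyl]ethoxide | [Li]OCCc1c(OCOC)cc(F)cc1OCOC | intermediate
5 | tert-butyl{2-[4-fluoro-2,6-bis(methoxymethoxy)phenyl]ethoxy}dimethylsilane | CC(C)(C)[Si](C)(C)OCCc1c(OCOC)cc(F)cc1OCOC | intermediate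
6 | [3-(2-{[tert-butyl(dimethyl)silyl]oxy}ethyl)-6-fluoro-2,4-bis(methoxymethoxy)phenyl]lithium | CC(C)(C)[Si](C)(C)OCCc1c(OCOC)cc(F)c([Li])c1OCOC | intermediate
7 | [3-(2-{[tert-butyl(dimethyl)silyl]oxy}ethyl)-6-fluoro-2,4-bis(methoxymethoxy)phenyl]copper | CC(C)(C)[Si](C)(C)OCCc1c(OCOC)cc(F)c([Cu])c1OCOC | intermediate
8 | tert-butyl{2-[4-fluoro-2,6-bis(methoxymethoxy)-3-(3-methylbut-2-en-1-yl)phenyl]ethoxy}dimethylsilane | CC(C)(C)[Si](C)(C)OCCc1c(OCOC)cc(F)c(CC=C(C)C)c1OCOC | intermediate
9 | methyl vanillate (methyl 4-hydroxy-3-methoxybenzoate) | COC(=O)c1ccc(O)c(OC)c1 | starting material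
10 | methyl 3-methoxy-4-(methoxymethoxy)benzoate | COCOc1ccc(C(=O)OC)cc1OC | intermediate
11 | N-methoxy-3-[3-methoxy-4-(methoxymethoxy)phenyl]-N-methyl-3-oxopropanamide | COCOc1ccc(C(=O)CC(=O)N(C)OC)cc1OC | intermediate
12 | (3S)-3-hydroxy-N-methoxy-3-[3-methoxy-4-(methoxymethoxy)phenyl]-N-methylpropanamide | COc1cc([C@@H](O)CC(=O)N(C)OC)ccc1OCOC | intermediate
13 | (3S)-N-methoxy-3-[3-methoxy-4-(methoxymethoxy)phenyl]-N-methyl-3-[(triethylsilyl)oxy]propanamide | COc1cc([C@@H](O[Si](CC)(CC)CC)CC(=O)N(C)OC)ccc1OCOC | intermediate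
14 | [3-(2-{[tert-butyl(dimethyl)silyl]oxy}ethyl)-6-fluoro-2,4-bis(methoxymethoxy)-5-(3-methylbut-2-en-1-yl)phenyl]lithium | CC(C)(C)[Si](C)(C)OCCc1c(OCOC)c([Li])c(F)c(CC=C(C)C)c1OCOC | intermediate
15 | lithium hemiaminal alkoxide from 14 and 13 (tetrahedral adduct; new carbinol carbon unassigned) | COc1cc([C@@H](O[Si](CC)(CC)CC)CC(O[Li])(N(C)OC)c2c(OCOC)c(CCO[Si](C)(C)C(C)(C)C)c(OCOC)c(CC=C(C)C)c2F)ccc1OCOC | intermediate
16 | (3S)-1-[3-(2-{[tert-butyl(dimethyl)silyl]oxy}ethyl)-6-fluoro-2,4-bis(methoxymethoxy)-5-(3-methylbut-2-en-1-yl)phenyl]-3-[3-methoxy-4-(methoxymethoxy)phenyl]-3-[(triethylsilyl)oxy]propan-1-one | COc1cc([C@@H](O[Si](CC)(CC)CC)CC(=O)c2c(OCOC)c(CCO[Si](C)(C)C(C)(C)C)c(OCOC)c(CC=C(C)C)c2F)ccc1OCOC | intermediate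
17 | tetrabutylammonium (1S)-alkoxide of desilylated 16 | COc1cc([C@@H]([O-])CC(=O)c2c(OCOC)c(CCO[Si](C)(C)C(C)(C)C)c(OCOC)c(CC=C(C)C)c2F)ccc1OCOC.CCCC[N+](CCCC)(CCCC)CCCC | intermediate
18 | (2S)-6-(2-{[tert-butyl(dimethyl)silyl]oxy}ethyl)-2-[3-methoxy-4-(methoxymethoxy)phenyl]-5,7-bis(methoxymethoxy)-8-(3-methylbut-2-en-1-yl)-2,3-dihydro-4H-chromen-4-one | COc1cc([C@@H]2CC(=O)c3c(OCOC)c(CCO[Si](C)(C)C(C)(C)C)c(OCOC)c(CC=C(C)C)c3O2)ccc1OCOC | intermediate
19 | laxiflorin, (2S)-5,7-dihydroxy-2-(4-hydroxy-3-methoxyphenyl)-6-(2-hydroxyethyl)-8-(3-methylbut-2-en-1-yl)-2,3-dihydro-4H-chromen-4-one | COc1cc([C@@H]2CC(=O)c3c(O)c(CCO)c(O)c(CC=C(C)C)c3O2)ccc1O | target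

Total steps: 10. Longest linear sequence: 7 (steps 4 to 10); the ring A branch (steps 1 to 3) joins at step 8.

Steps most likely to fail

Step 2. Metalation may occur next to fluorine instead of between the MOM ethers, and such an aryllithium would lose LiF to an aryne at 0 °C. Fallback from 2: block both fluorine-flanked positions by in situ silylation (LDA, TMSCl, THF, −78 °C) to give [2-fluoro-4,6-bis(methoxymethoxy)-1,3-phenylene]bis(trimethylsilane) F1. Metalate the only ring hydrogen left (n-BuLi, Et2O, 0 °C), open ethylene oxide and silylate with TBSCl to give tert-butyl{2-[4-fluoro-2,6-bis(methoxymethoxy)-3,5-bis(trimethylsilyl)phenyl]ethoxy}dimethylsilane F2. Strip the aryl and alkyl silyl groups with Bu4NF in wet THF at 60 °C to 2-[4-fluoro-2,6-bis(methoxymethoxy)phenyl]ethanol F3, and re-silylate (TBSCl, imidazole, DMF) to come back at 5.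

Step 9. Retro-aldol cleavage or E1cB elimination of the β-oxygen may outrun the ring closure, or C2 may epimerise through base-induced ring opening of the product. Fallback from 16: cleave the TES ether (PPTS, MeOH, 0 °C) to (3S)-1-[3-(2-{[tert-butyl(dimethyl)silyl]oxy}ethyl)-6-fluoro-2,4-bis(methoxymethoxy)-5-(3-methylbut-2-en-1-yl)phenyl]-3-hydroxy-3-[3-methoxy-4-(methoxymethoxy)phenyl]propan-1-one F6. Oxidise with Dess–Martin periodinane to the corresponding propane-1,3-dione F7. Close the same O1–C8a bond through the enolate oxygen (K2CO3, DMF, 60 °C), which cannot undergo retro-aldol, to give 6-(2-{[tert-butyl(dimethyl)silyl]oxy}ethyl)-2-[3-methoxy-4-(methoxymethoxy)phenyl]-5,7-bis(methoxymethoxy)-8-(3-methylbut-2-en-1-yl)-4H-chromen-4-one F8. Set C2 last by copper hydride asymmetric 1,4-reduction (Cu(OAc)2, the DTBM-SEGPHOS enantiomer that a model flavone shows to give the (2S) product, PMHS, t-BuOH, toluene) to come back at 18.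

Step 8. The hindered, basic aryllithium 14 may enolise the Weinreb amide (with β-elimination of silanolate) or lose LiF on warming before it acylates. Fallback from 13: reduce with i-Bu2AlH (THF, −78 °C) to (3S)-3-[3-methoxy-4-(methoxymethoxy)phenyl]-3-[(triethylsilyl)oxy]propanal F4. Add 14 at −78 °C, where addition to the aldehyde is fast, to give (3S)-1-[3-(2-{[tert-butyl(dimethyl)silyl]oxy}ethyl)-6-fluoro-2,4-bis(methoxymethoxy)-5-(3-methylbut-2-en-1-yl)phenyl]-3-[3-methoxy-4-(methoxymethoxy)phenyl]-3-[(triethylsilyl)oxy]propan-1-ol F5 as both C1 epimers. Oxidise with Dess–Martin periodinane (NaHCO3, CH2Cl2) to come back at 16.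

Further compounds
F1 | step 2 | [2-fluoro-4,6-bis(methoxymethoxy)-1,3-phenylene]bis(trimethylsilane) | COCOc1cc(OCOC)c([Si](C)(C)C)c(F)c1[Si](C)(C)C
F2 | step 2 | tert-butyl{2-[4-fluoro-2,6-bis(methoxymethoxy)-3,5-bis(trimethylsilyl)phenyl]ethoxy}dimethylsilane | CC(C)(C)[Si](C)(C)OCCc1c(OCOC)c([Si](C)(C)C)c(F)c([Si](C)(C)C)c1OCOC
F3 | step 2 | 2-[4-fluoro-2,6-bis(methoxymethoxy)phenyl]ethanol | OCCc1c(OCOC)cc(F)cc1OCOC
F4 | step 8 | (3S)-3-[3-methoxy-4-(methoxymethoxy)phenyl]-3-[(triethylsilyl)oxy]propanal | COc1cc([C@@H](O[Si](CC)(CC)CC)CC=O)ccc1OCOC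
F5 | step 8 | (3S)-1-[3-(2-{[tert-butyl(dimethyl)silyl]oxy}ethyl)-6-fluoro-2,4-bis(methoxymethoxy)-5-(3-methylbut-2-en-1-yl)phenyl]-3-[3-methoxy-4-(methoxymethoxy)phenyl]-3-[(triethylsilyl)oxy]propan-1-ol | COc1cc([C@@H](O[Si](CC)(CC)CC)CC(O)c2c(OCOC)c(CCO[Si](C)(C)C(C)(C)C)c(OCOC)c(CC=C(C)C)c2F)ccc1OCOC
F6 | step 9 | (3S)-1-[3-(2-{[tert-butyl(dimethyl)silyl]oxy}ethyl)-6-fluoro-2,4-bis(methoxymethoxy)-5-(3-methylbut-2-en-1-yl)phenyl]-3-hydroxy-3-[3-methoxy-4-(methoxymethoxy)phenyl]propan-1-one | COc1cc([C@@H](O)CC(=O)c2c(OCOC)c(CCO[Si](C)(C)C(C)(C)C)c(OCOC)c(CC=C(C)C)c2F)ccc1OCOC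
F7 | step 9 | 1-[3-(2-{[tert-butyl(dimethyl)silyl]oxy}ethyl)-6-fluoro-2,4-bis(methoxymethoxy)-5-(3-methylbut-2-en-1-yl)phenyl]-3-[3-methoxy-4-(methoxymethoxy)phenyl]propane-1,3-dione | COc1cc(C(=O)CC(=O)c2c(OCOC)c(CCO[Si](C)(C)C(C)(C)C)c(OCOC)c(CC=C(C)C)c2F)ccc1OCOC
F8 | step 9 | 6-(2-{[tert-butyl(dimethyl)silyl]oxy}ethyl)-2-[3-methoxy-4-(methoxymethoxy)phenyl]-5,7-bis(methoxymethoxy)-8-(3-methylbut-2-en-1-yl)-4H-chromen-4-one | COc1cc(-c2cc(=O)c3c(OCOC)c(CCO[Si](C)(C)C(C)(C)C)c(OCOC)c(CC=C(C)C)c3o2)ccc1OCOC
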